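**Route in outline**

Locants: left decalin C1–C10 (ring A = C5–C10, ring B = C1–C5 plus C10; C9 carries the arylmethyl group); right decalin C1'–C10' (ring C = C5'–C10', ring D = C1'–C5' plus C10'); bridge C11 (on C4) and C12 (on C9').
Cuts, in retrosynthetic order: the two aryl O–SO3H bonds (back to a hydroquinone dimethyl ether); the C12 methylene (back to C12=O); C4–C11 by retro-Claisen to an allyl vinyl ether and, after retro-methylenation, to the ester of a C6 allylic alcohol with a C9' carboxylic acid; C9'–C12 by retro-[2,3]-Wittig–Still shift; C10'–C1' (ring D); C4=C5 (ring B); C10–C1; C9–CH3 and C9–CH2Ar.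
Forward: ring C is (S)-pulegone and ring D is closed on it by a Nozaki–Hiyama–Kishi reaction; ring A is cut out of (R)-pulegone and ring B is closed on it by aldol condensation; the decalins are joined at oxygen as an ester, the ester C=O is turned into C=CH2 (C11), and a [3,3] shift exchanges the C6–O–C12 link for the C4–C11 bond; deoxygenation, demethylation and sulfation finish.
Stereochemistry: C8' and C8 from the two pulegone enantiomers; C5' by equilibration to the trans ketone; C1' and C6 carbinols by CBS reduction; C9' by suprafacial [2,3] transfer from C1'–O; C9 by methylation anti to the C8 methyl; C10 by cuprate addition anti to the axial arylmethyl group; C4 by suprafacial [3,3] transfer from C6–O.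
Enabling feature: both bridge termini, C4 (ring B) and C9' (ring C), are methyl-bearing quaternary carbons allylic to a trisubstituted ring alkene (C5=C6 in ring A, C10'=C1' in ring D). Each is therefore the end of an allyl unit (C4–C5=C6, C9'–C10'=C1') whose far carbon (C6, C1') can have carried the oxygen from which a sigmatropic shift delivers carbon.

Key step: step 26

Remarks and assumptions
- The target is taken as drawn, the free bis(hydrogen sulfate); the last step therefore ends with a cold proton exchange, and the free acid should be kept cold.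
- Centres that are erased later (C9' in 7, C1' in 11, C6 in 27, the epoxide carbons of 21 and 30, the carbinol of 32) are carried as mixtures.
- "Cis" and "trans" refer to the faces of the ring concerned.

**Right half (rings C and D)**

Step 1
Reactants: 1 (S)-(−)-pulegone; 2 2-(2-bromoethyl)-1,3-dioxolane
Product: 5 trans ring C ketone (2R,5S)-2-[4-(1,3-dioxolan-2-yl)-2-methylbutan-2-yl]-5-methylcyclohexan-1-one, via Grignard reagent 3 (not isolated), via epimeric adduct 4 (not isolated)
Conditions: 2, Mg, THF, 25 °C; CuBr·SMe2 (0.2 equiv), 1, THF, −40 → 0 °C; aq NH4Cl; then KOH, EtOH/H2O, reflux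
Reagents that add atoms: none
Why: Copper-catalysed 1,4-addition of the Grignard reagent to the isopropylidene carbon builds the quaternary C4', and base equilibration of the epimerisable C5' centre should favour the trans (menthone-type, diequatorial) ketone, the minor cis epimer being recycled through the same equilibration while C8' comes unchanged from 1.

Step 2
Reactants: 5 trans ring C ketone
Product: 7 C9'-methyl ketone (epimers at C9'), via lithium enolate 6 (not isolated)
Conditions: LDA, THF, −78 °C; MeI, −78 → 0 °C
Reagents that add atoms: iodomethane, CI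
Why: Kinetic deprotonation should take a proton from the C9' methylene and not from the C5' methine next to the quaternary carbon, so enolate alkylation places the methyl on C9', whose configuration is irrelevant because it becomes sp2 in step 3.

Step 3
Reactants: 7 C9'-methyl ketone
Product: 9 enol triflate (C9'=C10' tetrasubstituted; triflate on C10'), via potassium enolate 8 (not isolated)
Conditions: KHMDS, THF, −78 °C; PhNTf2, −78 → 0 °C
Reagents that add atoms: N-phenylbis(trifluoromethanesulfonimide), O=S(=O)(N(c1ccccc1)S(=O)(=O)C(F)(F)F)C(F)(F)F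
Why: Enolate O-sulfonylation; enolisation toward C5' would force the tertiary alkyl group into the enolate plane (allylic 1,2-strain), so the enolate should form toward the methyl-bearing C9' and C5' keeps its configuration.

Step 4
Reactants: 9 enol triflate
Product: 10 aldehyde enol triflate (C1' aldehyde)
Conditions: 2 M HCl, THF, 25 °C
Reagents that add atoms: water, O
Why: Acid hydrolysis of the dioxolane; enol triflates tolerate aqueous acid and the aldehyde has no stereocentre alpha to it.

Step 5
Reactants: 10 aldehyde enol triflate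
Product: 11 4,4,7,8-tetramethyl-1,2,3,4,4a,5,6,7-octahydronaphthalen-1-ol (mixture of C1' epimers)
Conditions: CrCl2 (6 equiv), NiCl2 (5 mol %), degassed DMF, 25 → 50 °C
Reagents that add atoms: none
Why: Intramolecular Nozaki–Hiyama–Kishi reaction: zerovalent nickel inserts into the C10'–OTf bond, transmetallation to trivalent chromium gives an alkenylchromium species, and this adds to the C1' aldehyde in a 6-exo-trig closure of ring D helped by the C4' gem-dimethyl group, the carbinol configuration being corrected in steps 6 and 7.

Step 6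
Reactants: 11 allylic alcohol mixture
Product: 12 4,4,7,8-tetramethyl-3,4,4a,5,6,7-hexahydronaphthalen-1(2H)-one (C1' ketone conjugated to C10'=C9')
Conditions: Dess–Martin periodinane, NaHCO3, CH2Cl2, 25 °C
Reagents that add atoms: none
Why: Dess–Martin oxidation under buffered, non-basic conditions converges both epimers on one enone without forming a dienolate that could disturb C8'.

Step 7
Reactants: 12 bicyclic enone
Product: 13 (1'S)-allylic alcohol (C1'–OH trans to C5'–H; on the face opposite the C8' methyl)
Conditions: (R)-2-methyl-CBS-oxazaborolidine ((3aR)-1-methyl-3,3-diphenyltetrahydro-1H,3H-pyrrolo[1,2-c][1,3,2]oxazaborole, 0.3 equiv), BH3·SMe2, THF, −20 °C; MeOH, then H2O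
Reagents that add atoms: none
Why: Corey–Bakshi–Shibata reduction in which the tetrasubstituted alkene arm acts as the large group and the C2' methylene as the small one, so the (R)-catalyst should deliver hydride under reagent control to give the (S)-carbinol.

Step 8
Reactants: 13 (1'S)-allylic alcohol
Product: 15 tributylstannylmethyl ether of 13, via potassium alkoxide 14 (not isolated)
Conditions: KH, 18-crown-6 (cat.), THF, 0 °C; Bu3SnCH2I, 0 → 25 °C
Reagents that add atoms: (iodomethyl)tributylstannane, CCCC[Sn](CCCC)(CCCC)CI
Why: Williamson etherification of the potassium alkoxide with a reactive primary iodide; only the O–H bond is exchanged, so C1' keeps its configuration.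

Step 9
Reactants: 15 stannylmethyl ether
Product: 17 (1,2,5,5-tetramethyl-1,2,3,4,4a,5,6,7-octahydronaphthalen-1-yl)methanol (C9' quaternary; CH2OH = C12 trans to the C8' methyl; C10'=C1'), via lithiomethyl ether 16 (not isolated)
Conditions: n-BuLi, THF, −78 → −20 °C; H2O
Reagents that add atoms: none
Why: Tin–lithium exchange and [2,3]-Wittig–Still rearrangement: the oxygen-bound carbanion is delivered suprafacially through a five-membered transition state to C9' on the face that carried the C1' oxygen (held pseudoaxial by allylic 1,3-strain with the C9' methyl), which is the face anti to the C8' methyl, so C9' is set as the alkene moves to C10'=C1'.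

Step 10
Reactants: 17 neopentyl alcohol
Product: 18 1,2,5,5-tetramethyl-1,2,3,4,4a,5,6,7-octahydronaphthalene-1-carbaldehyde
Conditions: Dess–Martin periodinane, NaHCO3, CH2Cl2, 25 °C
Reagents that add atoms: none
Why: Dess–Martin oxidation of a neopentyl primary alcohol; the alpha carbon is quaternary, so neither epimerisation nor migration of the alkene into conjugation is possible.

Step 11
Reactants: 18 aldehyde
Product: 19 right-half acid 1,2,5,5-tetramethyl-1,2,3,4,4a,5,6,7-octahydronaphthalene-1-carboxylic acid (acid carbon = C12)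
Conditions: NaClO2, NaH2PO4, 2-methyl-2-butene, t-BuOH/H2O, 25 °C
Reagents that add atoms: sodium chlorite, [Na+].[O-]Cl=O
Why: Pinnick oxidation, with the hypochlorite scavenger protecting the trisubstituted C10'=C1' alkene.

**Left half (rings A and B)**

Step 12
Reactants: 20 (R)-(+)-pulegone
Product: 21 pulegone oxide 2,2,6-trimethyl-1-oxaspiro[2.5]octan-4-one (mixture of epoxide diastereomers)
Conditions: 30% H2O2, LiOH, MeOH, 0 → 25 °C
Reagents that add atoms: hydrogen peroxide, OO
Why: Weitz–Scheffer epoxidation of the enone; the remote methyl stereocentre is untouched and both epoxide diastereomers converge in step 13.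

Step 13
Reactants: 21 pulegone oxide
Product: 22 (5R)-5-methyl-2-(phenylsulfanyl)cyclohexan-1-one (C2 epimers)
Conditions: PhSNa, THF, reflux; H2O
Reagents that add atoms: sodium benzenethiolate, [Na+].[S-]c1ccccc1
Why: The thiolate opens the epoxide at the ring carbon alpha to the ketone and the resulting tertiary alkoxide undergoes retro-aldol loss of acetone, leaving the alpha-phenylthio ketone.

Step 14
Reactants: 22 phenylthio ketone
Product: 24 (R)-5-methylcyclohex-2-en-1-one, via sulfoxide 23 (not isolated)
Conditions: mCPBA, CH2Cl2, −78 → −20 °C; then CaCO3, toluene, 110 °C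
Reagents that add atoms: none
Why: Sulfide oxidation and thermal syn-elimination of the sulfoxide; only C3 carries beta hydrogens, so the alkene is formed in conjugation at the position fixed by where sulfur sat.

Step 15
Reactants: 24 (R)-5-methylcyclohex-2-en-1-one; 25 2,5-dimethoxybenzyl bromide
Product: 27 (5R)-6-(2,5-dimethoxybenzyl)-5-methylcyclohex-2-en-1-one (C6 epimers), via lithium dienolate 26 (not isolated)
Conditions: LDA, THF, −78 °C; 25, −78 → −20 °C
Reagents that add atoms: none
Why: Kinetic alpha'-deprotonation of the enone gives the cross-conjugated enolate, which is benzylated at C6 (the future C9), the new centre being reset in step 16.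

Step 16
Reactants: 27 benzylated enone
Product: 29 (5R,6R)-6-(2,5-dimethoxybenzyl)-5,6-dimethylcyclohex-2-en-1-one (C6 methyl trans to the C5 methyl), via lithium dienolate 28 (not isolated)
Conditions: LDA, THF, −78 °C; MeI, DMPU, −78 → 0 °C
Reagents that add atoms: iodomethane, CI
Why: Alkylation of the fully substituted alpha'-enolate: allylic 1,2-strain with the arylmethyl group turns the neighbouring methyl pseudoaxial, so iodomethane should enter on the opposite face and give the quaternary carbon (future C9) with methyl trans and arylmethyl cis to the future C8 methyl, which is why the benzyl group is introduced first.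

Step 17
Reactants: 29 quaternary enone
Product: 30 2,3-epoxy ketone of 29 (mixture of epoxide diastereomers)
Conditions: 30% H2O2, NaOH, MeOH, 0 → 25 °C
Reagents that add atoms: hydrogen peroxide, OO
Why: Nucleophilic epoxidation of the enone; the epoxide configuration is erased in step 18, so any facial mixture is acceptable.

Step 18
Reactants: 30 epoxy ketone
Product: 32 4-(2,5-dimethoxybenzyl)-4,5-dimethylcyclohex-2-en-1-ol (carbinol epimers), via epoxy hydrazone 31 (not isolated)
Conditions: N2H4·H2O, AcOH (cat.), MeOH, 0 → 25 °C
Reagents that add atoms: none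
Why: Wharton transposition: the hydrazone of the epoxy ketone opens the epoxide to a vinyl diazene that loses N2, which moves oxygen from the old carbonyl carbon (future C10) to the future C6 and places the alkene next to the quaternary carbon.

Step 19
Reactants: 32 transposed allylic alcohol
Product: 33 (4R,5R)-4-(2,5-dimethoxybenzyl)-4,5-dimethylcyclohex-2-en-1-one
Conditions: Dess–Martin periodinane, NaHCO3, CH2Cl2, 25 °C
Reagents that add atoms: none
Why: Oxidation of the allylic alcohol gives the transposed enone; neither C8 (beta) nor the quaternary C9 (gamma) can epimerise.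

Step 20
Reactants: 33 ring A enone; 34 2-(3-chloropropyl)-2-methyl-1,3-dioxolane
Product: 36 4-(2,5-dimethoxybenzyl)-4,5-dimethyl-3-[3-(2-methyl-1,3-dioxolan-2-yl)propyl]cyclohexan-1-one (C10 chain trans to the C9 arylmethyl group; cis to the C9 methyl), via Grignard reagent 35 (not isolated)
Conditions: 34, Mg (activated), THF, 65 °C; CuBr·SMe2 (0.3 equiv), 33, THF, −78 → −20 °C; aq NH4Cl
Reagents that add atoms: none
Why: Copper-catalysed conjugate addition; in the half-chair with the C8 methyl equatorial the C9 arylmethyl group is axial, and stereoelectronically preferred axial attack at C10 comes anti to it and trans to the C8 methyl, which should set C10.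

Step 21
Reactants: 36 ketal ketone
Product: 37 4-(2,5-dimethoxybenzyl)-4,5-dimethyl-3-(4-oxopentyl)cyclohexan-1-one
Conditions: 1 M HCl, THF, 25 °C
Reagents that add atoms: water, O
Why: Acid hydrolysis of the ketal; no stereocentre is alpha to either carbonyl.

Step 22
Reactants: 37 diketone
Product: 38 4-(2,5-dimethoxybenzyl)-3,4,8-trimethyl-3,4,4a,5,6,7-hexahydronaphthalen-1(2H)-one (C6 ketone; C4=C5 tetrasubstituted)
Conditions: KOH, MeOH, 65 °C
Reagents that add atoms: none
Why: Intramolecular aldol condensation in the 6-(enolexo)-exo-trig mode: the C5 enolate adds to the chain ketone to close ring B and dehydration gives the conjugated enone, whereas the other enolates lead only to eight-membered or bridged aldols that cannot dehydrate and revert, and C10 is not acidic.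

Step 23
Reactants: 38 bicyclic enone
Product: 39 (6S)-allylic alcohol (C6–OH cis to C10–H)
Conditions: (R)-2-methyl-CBS-oxazaborolidine ((3aR)-1-methyl-3,3-diphenyltetrahydro-1H,3H-pyrrolo[1,2-c][1,3,2]oxazaborole, 1.0 equiv), BH3·SMe2, toluene, −30 °C; MeOH, then H2O
Reagents that add atoms: none
Why: Corey–Bakshi–Shibata reduction with the alkylidene arm (whose C4 methyl blocks the oxygen lone pair on that side) as the large group, so the (R)-catalyst should give the (S)-carbinol, the hydroxyl on the face of C10–H, under reagent control.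

**Union and endgame**

Step 24
Reactants: 19 right-half acid; 39 (6S)-allylic alcohol
Product: 42 allylic ester (C6–O–C12(=O)–C9'), via acid chloride 40 (not isolated), via sodium alkoxide 41 (not isolated)
Conditions: 19, Me2C=C(Cl)NMe2, CH2Cl2, 0 → 25 °C; 39, NaHMDS, THF, −78 °C, then 40, −78 → 40 °C
Reagents that add atoms: none
Why: Acylation of a preformed alkoxide by an acid chloride made under neutral conditions; the acid chloride has no alpha hydrogen, so it can neither form a ketene nor epimerise, and C6 keeps its configuration because only its O–H bond is exchanged.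

Step 25
Reactants: 42 allylic ester
Product: 43 allyl vinyl ether (ester C=O replaced by C=CH2; the new CH2 is C11)
Conditions: Cp2TiMe2 (3 equiv), toluene, 70 °C, dark; filtration through basic Al2O3
Reagents that add atoms: dimethyltitanocene, C[Ti+2]C.c1cc[cH-]c1.c1cc[cH-]c1
Why: Petasis methylenation: thermally generated titanocene methylidene adds across the ester C=O and the oxatitanacyclobutane collapses to the enol ether; the reagent is not Lewis acidic, so the ionisable allylic C6–O bond should survive, and the ester has no alpha hydrogen to enolise.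

Step 26
Reactants: 43 allyl vinyl ether
Product: 44 bridge ketone (C4 quaternary; C4–C11H2–C12(=O)–C9'; C5=C6)
Conditions: degassed toluene, Et3N (1 vol %), base-washed sealed tube, 150 °C
Reagents that add atoms: none
Why: A concerted, suprafacial [3,3]-sigmatropic (Claisen) rearrangement of the allyl unit O–C6–C5=C4 and the vinyl unit O–C12=C11 through a six-membered transition state forms C4–C11, breaks C6–O, moves the alkene to C5=C6 and turns C12 into a ketone, the new C=O bond being the driving force. The closest known reaction type is the Claisen rearrangement of 2-substituted allyl vinyl ethers made by ester methylenation, including cyclohexenyl cases that create quaternary carbons; joining two decalins this congested extends that precedent in degree, not in kind. No ring is closed: the oxygen link between the decalins is exchanged for the carbon bridge. The one new stereocentre, C4, is controlled by the C6 carbinol configuration from step 23, because the cyclic allyl unit lets C11 reach only the face of C4 that carried the oxygen, which places C11 cis to C10–H and the C4 methyl on the other face. The step needs this facial selectivity and a C6–O bond aligned with the alkene π system; allylic 1,3-strain between the C6 oxygen and the C4 methyl holds that bond pseudoaxial, and base-washed glass with a trace of amine suppresses acid-induced ionisation of the enol ether. Since no enolate or free ion is involved, neither C10 nor the alkene position can be scrambled, and the bond between two neopentyl-type centres is made without a substitution at a neopentyl carbon.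

Step 27
Reactants: 44 bridge ketone
Product: 46 deoxygenated dimethyl ether (C11 and C12 both CH2), via hydrazone 45 (not isolated)
Conditions: anhydrous N2H4, N2H4·2HCl, triethylene glycol, 130 °C; then KOH, 210 °C, under N2
Reagents that add atoms: none
Why: Wolff–Kishner reduction under forcing anhydrous conditions suited to hindered ketones; the anionic pathway avoids a radical or cation at C12, which is homoallylic to C10'=C1' and could trigger vinyl migration, and both neighbours of C12 carry no epimerisable hydrogen.

Step 28
Reactants: 46 deoxygenated dimethyl ether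
Product: 47 quinone (2-substituted 1,4-benzoquinone)
Conditions: (NH4)2Ce(NO3)6 (2.5 equiv), MeCN/H2O, 0 °C
Reagents that add atoms: water, O
Why: Oxidative demethylation of the 1,4-dimethoxyarene by tetravalent cerium (two one-electron oxidations, attack of water at the oxygen-bearing ring carbons, loss of methanol); the isolated trisubstituted alkenes are much harder to oxidise than the electron-rich arene.

Step 29
Reactants: 47 quinone
Product: 48 hydroquinone
Conditions: Na2S2O4, EtOAc/H2O, 25 °C, under Ar
Reagents that add atoms: none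
Why: Dithionite reduction of the quinone to the hydroquinone, which is used at once because it is air-sensitive.

Step 30
Reactants: 48 hydroquinone
Product: 50 target, via bis(pyridinium) disulfate 49 (not isolated)
Conditions: SO3·pyridine (6 equiv), pyridine, 25 → 50 °C; then sulfonic acid resin (H+ form), MeOH/H2O, 0 °C, freeze-drying
Reagents that add atoms: sulfur trioxide pyridine complex, O=S(=O)([O-])[n+]1ccccc1
Why: O-Sulfation of both phenols by the sulfur trioxide–amine complex and cold proton exchange of the pyridinium salt to the free hydrogen sulfates, kept cold and brief so that the strong acid does not protonate the ring alkenes.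

**Compound list**

1 | (S)-(−)-pulegone, (5S)-5-methyl-2-(propan-2-ylidene)cyclohexan-1-one | C[C@H]1CCC(=C(C)C)C(=O)C1 | starting material
2 | 2-(2-bromoethyl)-1,3-dioxolane | BrCCC1OCCO1 | starting material
3 | [2-(1,3-dioxolan-2-yl)ethyl]magnesium bromide | Br[Mg]CCC1OCCO1 | intermediate
4 | (5S)-2-[4-(1,3-dioxolan-2-yl)-2-methylbutan-2-yl]-5-methylcyclohexan-1-one, mixture of C2 epimers | O=C1C[C@@H](C)CCC1C(C)(C)CCC2OCCO2 | intermediate
5 | (2R,5S)-2-[4-(1,3-dioxolan-2-yl)-2-methylbutan-2-yl]-5-methylcyclohexan-1-one (trans) | O=C1C[C@@H](C)CC[C@@H]1C(C)(C)CCC2OCCO2 | intermediate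
6 | kinetic lithium enolate of 5 (C9'=C10'–OLi) | [Li]OC1=C[C@@H](C)CC[C@@H]1C(C)(C)CCC2OCCO2 | intermediate
7 | C9'-methyl ketone, 6-[4-(1,3-dioxolan-2-yl)-2-methylbutan-2-yl]-2,3-dimethylcyclohexan-1-one, epimers at the new methyl carbon | O=C1C(C)[C@@H](C)CC[C@@H]1C(C)(C)CCC2OCCO2 | intermediate
8 | potassium enolate of 7 toward C9' | [K]OC1=C(C)[C@@H](C)CC[C@@H]1C(C)(C)CCC2OCCO2 | intermediate
9 | enol triflate of 7 (C9'=C10', triflate on C10') | O=S(=O)(OC1=C(C)[C@@H](C)CC[C@@H]1C(C)(C)CCC2OCCO2)C(F)(F)F | intermediate
10 | aldehyde enol triflate (C1' aldehyde) | O=S(=O)(OC1=C(C)[C@@H](C)CC[C@@H]1C(C)(C)CCC=O)C(F)(F)F | intermediate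
11 | 4,4,7,8-tetramethyl-1,2,3,4,4a,5,6,7-octahydronaphthalen-1-ol, C1' epimers | CC1=C2C(O)CCC(C)(C)[C@H]2CC[C@@H]1C | intermediate
12 | 4,4,7,8-tetramethyl-3,4,4a,5,6,7-hexahydronaphthalen-1(2H)-one | CC1=C2C(=O)CCC(C)(C)[C@H]2CC[C@@H]1C | intermediate
13 | (1'S)-allylic alcohol, C1'–OH trans to C5'–H | CC1=C2[C@@H](O)CCC(C)(C)[C@H]2CC[C@@H]1C | intermediate
14 | potassium alkoxide of 13 | CC1=C2[C@@H](O[K])CCC(C)(C)[C@H]2CC[C@@H]1C | intermediate
15 | tributylstannylmethyl ether of 13 | CC1=C2[C@@H](OC[Sn](CCCC)(CCCC)CCCC)CCC(C)(C)[C@H]2CC[C@@H]1C | intermediate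
16 | lithiomethyl ether of 13 | CC1=C2[C@@H](OC[Li])CCC(C)(C)[C@H]2CC[C@@H]1C | intermediate
17 | (1,2,5,5-tetramethyl-1,2,3,4,4a,5,6,7-octahydronaphthalen-1-yl)methanol, CH2OH trans to the C8' methyl | OC[C@@]1(C)C2=CCCC(C)(C)[C@H]2CC[C@@H]1C | intermediate
18 | 1,2,5,5-tetramethyl-1,2,3,4,4a,5,6,7-octahydronaphthalene-1-carbaldehyde | O=C[C@@]1(C)C2=CCCC(C)(C)[C@H]2CC[C@@H]1C | intermediate
19 | 1,2,5,5-tetramethyl-1,2,3,4,4a,5,6,7-octahydronaphthalene-1-carboxylic acid (right-half acid) | OC(=O)[C@@]1(C)C2=CCCC(C)(C)[C@H]2CC[C@@H]1C | intermediate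
20 | (R)-(+)-pulegone | C[C@@H]1CCC(=C(C)C)C(=O)C1 | starting material
21 | pulegone oxide, 2,2,6-trimethyl-1-oxaspiro[2.5]octan-4-one, epoxide diastereomers | C[C@@H]1CCC2(OC2(C)C)C(=O)C1 | intermediate
22 | (5R)-5-methyl-2-(phenylsulfanyl)cyclohexan-1-one, C2 epimers | C[C@@H]1CCC(Sc2ccccc2)C(=O)C1 | intermediate
23 | (5R)-5-methyl-2-(phenylsulfinyl)cyclohexan-1-one | C[C@@H]1CCC(S(=O)c2ccccc2)C(=O)C1 | intermediate
24 | (R)-5-methylcyclohex-2-en-1-one | C[C@@H]1CC=CC(=O)C1 | intermediate
25 | 2,5-dimethoxybenzyl bromide | COc1ccc(OC)c(CBr)c1 | starting material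
26 | lithium dienolate of 24 | C[C@@H]1CC=CC(O[Li])=C1 | intermediate
27 | (5R)-6-(2,5-dimethoxybenzyl)-5-methylcyclohex-2-en-1-one, C6 epimers | C[C@@H]1CC=CC(=O)C1Cc1cc(OC)ccc1OC | intermediate
28 | lithium dienolate of 27 | C[C@@H]1CC=CC(O[Li])=C1Cc1cc(OC)ccc1OC | intermediate
29 | (5R,6R)-6-(2,5-dimethoxybenzyl)-5,6-dimethylcyclohex-2-en-1-one | C[C@@H]1CC=CC(=O)[C@]1(C)Cc1cc(OC)ccc1OC | intermediate
30 | 2,3-epoxy ketone of 29, epoxide diastereomers | C[C@@H]1CC2OC2C(=O)[C@]1(C)Cc1cc(OC)ccc1OC | intermediate
31 | hydrazone of 30 | C[C@@H]1CC2OC2C(=NN)[C@]1(C)Cc1cc(OC)ccc1OC | intermediate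
32 | 4-(2,5-dimethoxybenzyl)-4,5-dimethylcyclohex-2-en-1-ol, carbinol epimers | C[C@@H]1CC(O)C=C[C@]1(C)Cc1cc(OC)ccc1OC | intermediate
33 | (4R,5R)-4-(2,5-dimethoxybenzyl)-4,5-dimethylcyclohex-2-en-1-one (ring A enone) | C[C@@H]1CC(=O)C=C[C@]1(C)Cc1cc(OC)ccc1OC | intermediate
34 | 2-(3-chloropropyl)-2-methyl-1,3-dioxolane | CC1(CCCCl)OCCO1 | starting material
35 | [3-(2-methyl-1,3-dioxolan-2-yl)propyl]magnesium chloride | CC1(CCC[Mg]Cl)OCCO1 | intermediate
36 | ring A ketone with the ketal chain on C10, trans to the arylmethyl group | C[C@@H]1CC(=O)C[C@@H](CCCC2(C)OCCO2)[C@]1(C)Cc1cc(OC)ccc1OC | intermediate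
37 | 4-(2,5-dimethoxybenzyl)-4,5-dimethyl-3-(4-oxopentyl)cyclohexan-1-one | C[C@@H]1CC(=O)C[C@@H](CCCC(C)=O)[C@]1(C)Cc1cc(OC)ccc1OC | intermediate
38 | 4-(2,5-dimethoxybenzyl)-3,4,8-trimethyl-3,4,4a,5,6,7-hexahydronaphthalen-1(2H)-one (left bicyclic enone) | C[C@@H]1CC(=O)C2=C(C)CCC[C@H]2[C@]1(C)Cc1cc(OC)ccc1OC | intermediate
39 | (6S)-allylic alcohol, C6–OH cis to C10–H | C[C@@H]1C[C@H](O)C2=C(C)CCC[C@H]2[C@]1(C)Cc1cc(OC)ccc1OC | intermediate
40 | acid chloride of 19 | ClC(=O)[C@@]1(C)C2=CCCC(C)(C)[C@H]2CC[C@@H]1C | intermediate
41 | sodium alkoxide of 39 | C[C@@H]1C[C@H](O[Na])C2=C(C)CCC[C@H]2[C@]1(C)Cc1cc(OC)ccc1OC | intermediate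
42 | allylic ester of 39 with 19 | C[C@@H]1C[C@H](OC(=O)[C@@]3(C)C4=CCCC(C)(C)[C@H]4CC[C@@H]3C)C2=C(C)CCC[C@H]2[C@]1(C)Cc1cc(OC)ccc1OC | intermediate
43 | allyl vinyl ether (C12=C11H2) | C[C@@H]1C[C@H](OC(=C)[C@@]3(C)C4=CCCC(C)(C)[C@H]4CC[C@@H]3C)C2=C(C)CCC[C@H]2[C@]1(C)Cc1cc(OC)ccc1OC | intermediate
44 | bridge ketone (C12=O), full carbon skeleton | C[C@@H]1CC=C2[C@@H](CCC[C@@]2(C)CC(=O)[C@@]2(C)C3=CCCC(C)(C)[C@H]3CC[C@@H]2C)[C@]1(C)Cc1cc(OC)ccc1OC | intermediate
45 | hydrazone of 44 | C[C@@H]1CC=C2[C@@H](CCC[C@@]2(C)CC(=NN)[C@@]2(C)C3=CCCC(C)(C)[C@H]3CC[C@@H]2C)[C@]1(C)Cc1cc(OC)ccc1OC | intermediate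
46 | deoxygenated hydroquinone dimethyl ether | C[C@@H]1CC=C2[C@@H](CCC[C@@]2(C)CC[C@@]2(C)C3=CCCC(C)(C)[C@H]3CC[C@@H]2C)[C@]1(C)Cc1cc(OC)ccc1OC | intermediate
47 | quinone | C[C@@H]1CC=C2[C@@H](CCC[C@@]2(C)CC[C@@]2(C)C3=CCCC(C)(C)[C@H]3CC[C@@H]2C)[C@]1(C)CC1=CC(=O)C=CC1=O | intermediate
48 | hydroquinone | C[C@@H]1CC=C2[C@@H](CCC[C@@]2(C)CC[C@@]2(C)C3=CCCC(C)(C)[C@H]3CC[C@@H]2C)[C@]1(C)Cc1cc(O)ccc1O | intermediate
49 | bis(pyridinium) disulfate of 48 | C[C@@H]1CC=C2[C@@H](CCC[C@@]2(C)CC[C@@]2(C)C3=CCCC(C)(C)[C@H]3CC[C@@H]2C)[C@]1(C)Cc1cc(OS(=O)(=O)[O-])ccc1OS(=O)(=O)[O-].c1cc[nH+]cc1.c1cc[nH+]cc1 | intermediate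
50 | target | C[C@@H]1CC=C2[C@@H](CCC[C@@]2(C)CC[C@@]2(C)C3=CCCC(C)(C)[C@H]3CC[C@@H]2C)[C@]1(C)Cc1cc(OS(=O)(=O)O)ccc1OS(=O)(=O)O | target

**Step count**

Total: 30 steps. Longest linear sequence: 19 steps (steps 12–23 from (R)-pulegone 20, then steps 24–30).

**The three steps most likely to fail, in route order**

Step 24 (ester union). The acyl substitution joins a neopentyl-type acid chloride to a hindered secondary alkoxide and may be too slow to compete with decomposition of the alkoxide. The fallback activates the alcohol instead of the acid. It sets out from enone 38 and acid 19. Enone 38 is reduced with the enantiomeric catalyst ((S)-2-methyl-CBS-oxazaborolidine, BH3·SMe2) to the C6-epimeric allylic alcohol F1. A Mitsunobu esterification of F1 with 19 (PPh3, DIAD, toluene, 0 → 25 °C) lets the carboxylate displace the activated oxygen at C6 with inversion, which returns the route at ester 42.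

Step 26 (key rearrangement). At the temperature needed, the sigmatropic shift may be outrun by fragmentation of the enol ether (elimination to a diene and a methyl ketone) or by ionisation and recombination without stereocontrol. The fallback makes the C4–C11 bond by copper-mediated anti-SN2' allylic substitution and bypasses steps 24 to 27. It sets out from aldehyde 18 and enone 38 and returns at 46.
- Aldehyde 18 is methylenated (Ph3PCH3Br, KOt-Bu, THF) to the C9' vinyl compound F2.
- Selective hydroboration of the terminal alkene (9-BBN, THF; H2O2, NaOH) gives the primary alcohol F3.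
- An Appel reaction (CBr4, PPh3) gives the bromide F4, and Mg in THF gives the Grignard reagent F5, whose carbanion carbon (C11) is primary and unhindered.
- The C6-epimeric alcohol F1 (made from 38 as in the fallback to step 24) is acylated with picolinoyl chloride (Et3N, DMAP) to the picolinate F6.
- F5 and F6 with CuBr·SMe2 in THF at −40 °C should couple at C4 anti to the leaving group, i.e. on the face of C10–H, with the alkene moving to C5=C6. The product is 46.

Step 27 (deoxygenation). Hydrazone formation at a carbonyl flanked by a quaternary carbon and a neopentyl methylene may stay incomplete, and long heating in hot alkali may begin to cleave the aryl methyl ethers. The fallback removes the oxygen through an alkene and needs no radical or cation at C12. It sets out from ketone 44 and returns at 46.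
- Ketone 44, which can enolise only toward C11, is converted with KHMDS and PhNTf2 (THF, −78 °C) into the enol triflate F7.
- Reduction with Pd(OAc)2, PPh3, HCO2H and Bu3N in DMF at 60 °C (hydride transfer from formate on divalent palladium after oxidative addition of zerovalent palladium) gives the (E)-alkene F8.
- Diimide (TsNHNH2, NaOAc, DME/H2O, reflux) should saturate the 1,2-disubstituted alkene and leave the trisubstituted ring alkenes alone, giving 46.

**Further compounds**

F1 | step 24 | C6-epimeric (6R) allylic alcohol, C6–OH trans to C10–H | C[C@@H]1C[C@@H](O)C2=C(C)CCC[C@H]2[C@]1(C)Cc1cc(OC)ccc1OC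
F2 | step 26 | C9' vinyl compound, 1-ethenyl-1,2,5,5-tetramethyl-1,2,3,4,4a,5,6,7-octahydronaphthalene | C=C[C@@]1(C)C2=CCCC(C)(C)[C@H]2CC[C@@H]1C
F3 | step 26 | 2-(1,2,5,5-tetramethyl-1,2,3,4,4a,5,6,7-octahydronaphthalen-1-yl)ethan-1-ol | OCC[C@@]1(C)C2=CCCC(C)(C)[C@H]2CC[C@@H]1C
F4 | step 26 | corresponding primary bromide | BrCC[C@@]1(C)C2=CCCC(C)(C)[C@H]2CC[C@@H]1C
F5 | step 26 | corresponding Grignard reagent | Br[Mg]CC[C@@]1(C)C2=CCCC(C)(C)[C@H]2CC[C@@H]1C
F6 | step 26 | picolinate of F1 | C[C@@H]1C[C@@H](OC(=O)c3ccccn3)C2=C(C)CCC[C@H]2[C@]1(C)Cc1cc(OC)ccc1OC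
F7 | step 27 | enol triflate of 44 (C11=C12, triflate on C12) | C[C@@H]1CC=C2[C@@H](CCC[C@@]2(C)/C=C(\OS(=O)(=O)C(F)(F)F)[C@@]2(C)C3=CCCC(C)(C)[C@H]3CC[C@@H]2C)[C@]1(C)Cc1cc(OC)ccc1OC
F8 | step 27 | (E)-C11=C12 alkene | C[C@@H]1CC=C2[C@@H](CCC[C@@]2(C)/C=C/[C@@]2(C)C3=CCCC(C)(C)[C@H]3CC[C@@H]2C)[C@]1(C)Cc1cc(OC)ccc1OC
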